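I follow one ratio through this flask: h, the fraction of the charged starting material at which catalyst intermediate C, holding as much catalyst as catalyst intermediate A, takes up starting material as fast as catalyst intermediate A loses released group. It is the Michaelis constant over the charge, h = 0.184.

starting material 0.39 M; reagent 0.780 M; protic impurity 0.0195 M; free catalyst 0.78 mM; time 2.5 d

    reagent + free catalyst → catalyst intermediate A (k1 = 1.02 /M/s)
    catalyst intermediate A ⇌ released group + catalyst intermediate B (K2 = 0.28 M, k2 = 0.00260 /s)
    catalyst intermediate B → catalyst intermediate C (k3 = 0.405 /s)
    starting material + catalyst intermediate C ⇌ catalyst intermediate D (K4 = 7.23 /M, k4 = 0.0362 /M/s)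
    catalyst intermediate D ⇌ free catalyst + target (K5 = 4.1 M, k5 = 0.277 /s)
    reagent + released group ⇌ idle adduct, settled at all times (K6 = 1.40 /M)
    starting material + protic impurity → quenched substrate (k7 = 0.00933 /M/s)

- released group is meant together with its idle adduct
- run time (flask): 2.5 d

- part of the starting material that has reacted at 2.5 d
- share of the unused reagent that is free and not bound as idle adduct, at 2.5 d

What goes before the catalyst counts? The protic impurity is 5.00% of the starting material charged and has a pseudo-first-order half-life near 3.17 min, short against 2.5 d. So the catalyst starts on g = 0.950 of the charge.

How far does full speed reach? The neighbouring steps, at 0.405 /s, 0.277 /s and 0.796 /s, outrun 0.00260 /s. So while f, the fraction left, stands far above h, catalyst intermediate A is the resting state and its loss of released group is the rate-limiting step. At that speed the catalyst would turn over s = 1.12 of the charge in 2.5 d, more than g, so I expect this flask to reach the slow end.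

Where does it stand then? I join the ends: the speed goes as f/(f+h), which integrates to g − f + h·ln(g/f) = s, with the backward runs left out. At f = h the left side is 1.07, just short of s. The speed there is half of full, so the remainder lowers f by 0.0276. I expect f = 0.157, so c = 84.3%; for fr I make no hand figure.

The forecast gives 83% and 78%, with a limit on the catalyst that shifts “as substrate depletes”.

The flask gives 83.1% and 78.1%, so c stands 1.3 percentage points below my figure.

At 2.50 d this flask holds 47.1% of its catalyst as catalyst intermediate A and 51.8% as catalyst intermediate C, a ratio of 0.909, while f/h, with 17% of the starting material left, is 0.924. In the neighbour flask with 1.6 M of starting material, h falls to 0.0449 and s to 0.274, so the straight run less a short tail gives 27.1%. That neighbour flask reacts 26.6%.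

All constants were chosen freely; the flask was simulated.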